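## Analysis of the target

The target (20) is methyl 7-hydroxy-5-[2-(4-hydroxyphenyl)ethyl]-2,2-dimethyl-8-(3-methylbut-2-enyl)-2H-chromene-6-carboxylate. A fully substituted benzene ring A is fused through C4–C5 to a 2,2-dimethyl-2H-pyran ring B, and a separate 4-hydroxyphenyl ring C hangs from C6 on an ethylene bridge. Ring A is numbered C1 (CO2Me), C2 (OH), C3 (prenyl), C4 (pyran O), C5 (pyran CH=) and C6 (arylethyl), so six different substituents stand in a fixed order. There is no stereocentre and no stereogenic double bond, so the problem is one of regiochemistry only. The sensitive groups are the electron-rich chromene (acid, oxidants), the prenyl group ortho to a free phenol (acid closes it to a chroman, electrophilic oxidants attack it), two phenols of different acidity and the hydrogen-bonded salicylate ester. The difficulty is that substitution chemistry on a preformed resorcylate must tell C3 from C5 and O2 from O4. The strategy rests on one feature: C2, carrying OH, lies between C1 (ester) and C3 (prenyl), with oxygen again at C4. That is the 1,3-dioxygenation that results when one carbon is inserted between the two ends of a 3-acyloxy-1,4-enyne while the acyloxy group moves onto C4.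

## Retrosynthetic reasoning

Ring B is removed first. Cutting O4–CMe2 and C5–CH= leads back to triol 17 and 3-methylbut-2-enal 18. C5 is the only unsubstituted carbon of ring A and O4 its only ortho oxygen, so the forward condensation and oxa-6π closure can give one chromene only. The acid- and oxidant-sensitive pyran is thereby made last.

Triol 17 is traced to 16, in which O4 is a pivalate and the ring-C phenol a silyl ether. Both are phenol derivatives cleaved by methoxide, and the methyl ester exchanges degenerately, so one methanolysis should free both.

Ring A of 16 is cut at C1–C2 and C2–C3, which removes C2 as carbon monoxide 14 and opens the ring to the acyclic pivaloyloxy enyne 13. This is the cut that uses the feature above. C1 is the alkene terminus, C3 the alkyne terminus, and the oxygen on C4 is the pivalate that was on the carbinol carbon (future C5) before a 1,2-shift. The forward reaction must, under monovalent rhodium, shift the pivalate, close the ring and take up 14, and it reaches the aromatic oxidation level without any oxidant.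

In 13 the bond between the carbinol carbon and the alkyne is cut, together with the O-acyl bond. This gives enal 7 and 5-methylhex-4-en-1-yne 10. The forward step is a 1,2-addition of the lithium acetylide to the formyl group and trapping of the alkoxide as the pivalate.

The C=C bond of 7 (future C1=C6) is cut to aldehyde 4 and methyl glyoxylate 5. The forward aldol condensation must give the E isomer, formyl trans to ester, because this turns hydrogen and not the ester towards the bond that closes ring A.

Aldehyde 4 comes from 4-(4-hydroxyphenyl)butanoic acid 1 by esterification, silylation and partial reduction (through 2 and 3). Enyne 10 is cut at its propargylic C–C bond to prenyl bromide 8 and ethynylmagnesium bromide 9.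

## Alternatives that were turned down

Alternative 1: The arylethyl and ester groups are attached last to an intact chromene, by cutting C6–CH2 and C1–CO2Me through a C1–C6 aryne. The key step would give methyl 7-(methoxymethoxy)-5-{2-[4-(methoxymethoxy)phenyl]ethyl}-2,2-dimethyl-8-(3-methylbut-2-enyl)-2H-chromene-6-carboxylate A1.
- Forward step: the chloride 5-chloro-7-(methoxymethoxy)-2,2-dimethyl-8-(3-methylbut-2-enyl)-2H-chromene A2 is deprotonated by a hindered lithium amide between chlorine and the acetal oxygen and loses chloride. The Grignard reagent {2-[4-(methoxymethoxy)phenyl]ethyl}magnesium bromide A3 adds at C6, and the C1 arylmagnesium is quenched with a chloroformate.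
- For it: it is convergent and late, two bonds form in one flask, and the inductive effect of the C2 oxygen directs the nucleophile to C6. On convergence it is stronger than the chosen route.
- Against it: A2 is a chlorinated prenyl chromene whose own assembly needs the C-prenylation and chromenylation selectivities that the chosen route avoids. The strong base meets the benzylic–allylic CH2 of the prenyl group. C6 is the more hindered aryne terminus, and the C1 anion is flanked on both sides. Two acetal ethers must finally be removed with acid from a molecule that holds a chromene and a prenyl group ortho to a phenol.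
- Comparison: the chosen route ends with base and a mild condensation, and it places every substituent by the connectivity of an open chain.

Alternative 2: Ring A is made non-aromatic by cutting C1–C6 and C2–C3. The key step would give methyl trans-4-hydroxy-6-{2-[4-(methoxymethoxy)phenyl]ethyl}-3-(3-methylbut-2-enyl)-2-oxocyclohex-3-ene-1-carboxylate A4 (racemic).
- Forward step: a malonic diester adds under methoxide to the enone (3E)-1-[4-(methoxymethoxy)phenyl]-9-methyldeca-3,8-dien-5-one A5 (Michael addition), and the C3 enolate then closes onto a malonate ester (Claisen).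
- For it: this is the oldest and most dependable entry to 6-alkyl resorcylates. The closure can only give the six-membered ring, the reagents are cheap, and the sequence is shorter than the chosen one. On precedent and step count it is stronger.
- Against it: A4 is two hydrogens short of the arene. The usual dehydrogenating agents (halogens, quinones, metal oxidants) would attack the prenyl alkene or cyclise it oxidatively onto O2 or O4, which would build the wrong pyran. The enone also needs a cross-aldol at the methyl side of an unsymmetrical ketone.
- Comparison: the chosen carbonylation reaches the aromatic level without an oxidant, which is the one operation this alternative cannot avoid, and it differentiates O4 from O2.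

Alternative 3: Ring A comes from a [4+2] addition and cycloreversion, cutting C1–C2 and C5–C6. The key step would give methyl 3-(3-methylbut-2-enyl)-2,4-bis(trimethylsilyloxy)-6-{2-[4-(tert-butyldimethylsilyloxy)phenyl]ethyl}benzoate A6.
- Forward step: the diene 5,5-dimethyl-2-(3-methylbut-2-enyl)-1,3-bis(trimethylsilyloxy)cyclohexa-1,3-diene A7 adds to the ynoate methyl 5-[4-(tert-butyldimethylsilyloxy)phenyl]pent-2-ynoate A8, and the bicyclic adduct expels its gem-dimethyl bridge as a volatile alkene on heating.
- For it: the polarised partners fix the regiochemistry, no oxidant is needed, and one desilylation would give triol 17. The ring-forming event has better precedent than the chosen one, and the step count is similar or lower.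
- Against it: a β-alkyl ynoate is a weak dienophile and the diene is fully substituted, so temperatures near 200 °C are to be expected. Silyl migration, hydrogen shifts in the diene and ene reactions of the prenyl group compete at such temperatures. The C-prenylation of the cyclic dione competes with O-alkylation.
- Comparison: the chosen step would run catalytically near 60 °C, adds only carbon monoxide, and leaves O4 and O2 differentiated.

Key step: step 7

Remark on the chemistry: the target is achiral, so 6, 12, 13 and 15 are racemic (6 also a diastereomer mixture) and no stereocontrol is sought; methyl glyoxylate 5 is taken as the freshly distilled monomer.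

## Route

Step 1
Reactants: 1 4-(4-hydroxyphenyl)butanoic acid
Product: 2 methyl 4-(4-hydroxyphenyl)butanoate
Conditions: MeOH, H2SO4 (cat.), reflux
Reagents that add atoms: methanol (SMILES CO)
Why: Fischer esterification; the phenol is untouched in acidic methanol, and the ester is the oxidation level from which one hydride delivery reaches the aldehyde.

Step 2
Reactants: 2 methyl 4-(4-hydroxyphenyl)butanoate
Product: 3 methyl 4-[4-(tert-butyldimethylsilyloxy)phenyl]butanoate
Conditions: TBSCl, imidazole, DMF, rt
Reagents that add atoms: tert-butyldimethylsilyl chloride, CC(C)(C)[Si](C)(C)Cl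
Why: Imidazole-promoted silylation of the phenol; the aryl silyl ether should survive hydride, amine catalysis, the acetylide at low temperature and the rhodium step, and it falls together with the pivalate in step 8.

Step 3
Reactants: 3 methyl 4-[4-(tert-butyldimethylsilyloxy)phenyl]butanoate
Product: 4 4-[4-(tert-butyldimethylsilyloxy)phenyl]butanal
Conditions: i-Bu2AlH (1.1 equiv), CH2Cl2, −78 °C; MeOH, then aq. KNaC4H4O6
Reagents that add atoms: none
Why: Partial reduction of an unhindered methyl ester with one equivalent of i-Bu2AlH at −78 °C, where the reduction should stop at the aldehyde oxidation level until work-up.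

Step 4
Reactants: 4 4-[4-(tert-butyldimethylsilyloxy)phenyl]butanal; 5 methyl glyoxylate
Product: 7 methyl (2E)-5-[4-(tert-butyldimethylsilyloxy)phenyl]-3-formylpent-2-enoate, via aldol adduct 6 (not isolated)
Conditions: 5 (1.5 equiv), pyrrolidine (20 mol %), PhCO2H (20 mol %), toluene, 60 °C
Reagents that add atoms: none
Why: Amine-catalysed cross-aldol condensation: the enamine of 4 adds to the non-enolisable, highly electrophilic aldehyde of 5, and adduct 6 loses water by an E1cB path. The E isomer (formyl trans to ester) should prevail under the equilibrating iminium conditions, and it is the geometry step 7 needs.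

Step 5
Reactants: 8 prenyl bromide (1-bromo-3-methylbut-2-ene); 9 ethynylmagnesium bromide
Product: 10 5-methylhex-4-en-1-yne
Conditions: CuCl (5 mol %), THF, 0 °C to rt
Reagents that add atoms: none
Why: Copper-catalysed coupling of an alkynyl Grignard reagent with an allylic bromide; attack at the primary terminus (SN2) should dominate over SN2′, which would build a quaternary carbon. The volatile product is distilled and handled as a solution.

Step 6
Reactants: 10 5-methylhex-4-en-1-yne; 7 methyl (2E)-5-[4-(tert-butyldimethylsilyloxy)phenyl]-3-formylpent-2-enoate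
Product: 13 methyl (2E)-3-{2-[4-(tert-butyldimethylsilyloxy)phenyl]ethyl}-9-methyl-4-(pivaloyloxy)deca-2,8-dien-5-ynoate (racemic), via lithium acetylide 11 (not isolated), via lithium alkoxide 12 (not isolated)
Conditions: 10, n-BuLi, THF, −78 °C; 7, −78 °C; t-BuCOCl, −78 to 0 °C
Reagents that add atoms: pivaloyl chloride, CC(C)(C)C(=O)Cl
Why: Acetylide 11 should add 1,2 to the formyl group of 7 faster than to the ester or the conjugate position, and alkoxide 12 is acylated in the same flask. The E alkene keeps the alkoxide away from the ester, so no lactone can form. The new carbinol centre is formed without control (racemic) and is destroyed in step 7.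

Step 7
Reactants: 13 methyl (2E)-3-{2-[4-(tert-butyldimethylsilyloxy)phenyl]ethyl}-9-methyl-4-(pivaloyloxy)deca-2,8-dien-5-ynoate; 14 carbon monoxide
Product: 16 methyl 6-{2-[4-(tert-butyldimethylsilyloxy)phenyl]ethyl}-2-hydroxy-3-(3-methylbut-2-enyl)-4-(pivaloyloxy)benzoate, via keto tautomer 15 (not isolated)
Conditions: [Rh(CO)2Cl]2 (5 mol %), CO (1 atm), ClCH2CH2Cl, 60 °C
Reagents that add atoms: none
Why: Proposed new method: monovalent rhodium should bind the alkyne of 13, the pivalate carbonyl oxygen should attack the nearer alkyne carbon (future C4) through a five-membered acyloxonium ring, and the ester should end on C4, leaving a rhodium carbene on the prenyl-bearing carbon (future C3). The carbene and the C1=C6 alkene are then expected to close a rhodacyclohexadiene bound to C3 and C1, CO 14 inserts, and reductive elimination forms C1–C2 and C2–C3 (the same outcome follows from carbonylation of the carbene to a dienylketene and six-electron electrocyclisation). Dienone 15 should enolise at once to 16, since the C1 hydrogen lies between a ketone and an ester and the product is an arene whose O2–H is hydrogen-bonded to the ester. The closest known reaction type is the rhodium-catalysed carbonylative [5+1] annulation of 3-acyloxy-1,4-enynes with a terminal alkyne, which gives resorcinol monoesters; an alkyl-capped alkyne and an ester on the alkene terminus have not been shown. Ring A closes in a [5+1] mode, five carbons from the enyne and one from CO, and no stereocentre is created. The step needs 1,2- over 1,3-acyloxy migration (the latter gives an allenyl pivalate) and CO capture of the carbene over a 1,2-hydride shift from the neighbouring CH2. The substrate offers the bulky, electron-rich pivalate, which favours the five-membered migration path, an E alkene that turns hydrogen and not the ester towards the closing bond, and an aromatic end point that drains the 1,2 channel while the 1,3-shift stays reversible; these bias the outcome but do not guarantee it.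

Step 8
Reactants: 16 methyl 6-{2-[4-(tert-butyldimethylsilyloxy)phenyl]ethyl}-2-hydroxy-3-(3-methylbut-2-enyl)-4-(pivaloyloxy)benzoate
Product: 17 methyl 2,4-dihydroxy-6-[2-(4-hydroxyphenyl)ethyl]-3-(3-methylbut-2-enyl)benzoate
Conditions: NaOMe (4 equiv), MeOH, 0 °C to rt; 1 M HCl
Reagents that add atoms: none
Why: Methoxide should transesterify the aryl pivalate and attack silicon of the aryl silyl ether (both with phenoxide leaving groups), while exchange at the methyl ester is degenerate in methanol. No acid or oxidant meets the prenyl group.

Step 9
Reactants: 17 methyl 2,4-dihydroxy-6-[2-(4-hydroxyphenyl)ethyl]-3-(3-methylbut-2-enyl)benzoate; 18 3-methylbut-2-enal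
Product: 20 methyl 7-hydroxy-5-[2-(4-hydroxyphenyl)ethyl]-2,2-dimethyl-8-(3-methylbut-2-enyl)-2H-chromene-6-carboxylate, via ortho-quinone methide 19 (not isolated)
Conditions: 18 (3 equiv), ethylenediammonium diacetate (20 mol %), toluene, 110 °C
Reagents that add atoms: none
Why: Ammonium-salt-catalysed condensation of a resorcinol with an enal: C-alkylation at C5, loss of water to quinone methide 19, then oxa-6π electrocyclisation onto O4. C5 is the only free carbon of ring A and O4 its only ortho oxygen, so a single chromene is possible; the monohydric ring-C phenol lacks the nucleophilicity of the 1,3-dioxygenated ring and should stay out.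

## Compound list

1 | 4-(4-hydroxyphenyl)butanoic acid | OC(=O)CCCc1ccc(O)cc1 | starting material
2 | methyl 4-(4-hydroxyphenyl)butanoate | COC(=O)CCCc1ccc(O)cc1 | intermediate
3 | methyl 4-[4-(tert-butyldimethylsilyloxy)phenyl]butanoate | COC(=O)CCCc1ccc(O[Si](C)(C)C(C)(C)C)cc1 | intermediate
4 | 4-[4-(tert-butyldimethylsilyloxy)phenyl]butanal | O=CCCCc1ccc(O[Si](C)(C)C(C)(C)C)cc1 | intermediate
5 | methyl glyoxylate | COC(=O)C=O | starting material
6 | methyl 5-[4-(tert-butyldimethylsilyloxy)phenyl]-3-formyl-2-hydroxypentanoate (racemic diastereomer mixture) | COC(=O)C(O)C(C=O)CCc1ccc(O[Si](C)(C)C(C)(C)C)cc1 | intermediate (not isolated)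
7 | methyl (2E)-5-[4-(tert-butyldimethylsilyloxy)phenyl]-3-formylpent-2-enoate | COC(=O)/C=C(/C=O)CCc1ccc(O[Si](C)(C)C(C)(C)C)cc1 | intermediate
8 | prenyl bromide (1-bromo-3-methylbut-2-ene) | CC(C)=CCBr | starting material
9 | ethynylmagnesium bromide | C#C[Mg]Br | starting material
10 | 5-methylhex-4-en-1-yne | C#CCC=C(C)C | intermediate
11 | (5-methylhex-4-en-1-yn-1-yl)lithium | [Li]C#CCC=C(C)C | intermediate (not isolated)
12 | lithium alkoxide of methyl (2E)-3-{2-[4-(tert-butyldimethylsilyloxy)phenyl]ethyl}-4-hydroxy-9-methyldeca-2,8-dien-5-ynoate (racemic) | COC(=O)/C=C(CCc1ccc(O[Si](C)(C)C(C)(C)C)cc1)/C(O[Li])C#CCC=C(C)C | intermediate (not isolated)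
13 | methyl (2E)-3-{2-[4-(tert-butyldimethylsilyloxy)phenyl]ethyl}-9-methyl-4-(pivaloyloxy)deca-2,8-dien-5-ynoate (racemic) | COC(=O)/C=C(CCc1ccc(O[Si](C)(C)C(C)(C)C)cc1)/C(OC(=O)C(C)(C)C)C#CCC=C(C)C | intermediate
14 | carbon monoxide | [C-]#[O+] | starting material
15 | methyl 2-{2-[4-(tert-butyldimethylsilyloxy)phenyl]ethyl}-5-(3-methylbut-2-enyl)-6-oxo-4-(pivaloyloxy)cyclohexa-2,4-diene-1-carboxylate (racemic) | COC(=O)C1C(=O)C(CC=C(C)C)=C(OC(=O)C(C)(C)C)C=C1CCc1ccc(O[Si](C)(C)C(C)(C)C)cc1 | intermediate (not isolated)
16 | methyl 6-{2-[4-(tert-butyldimethylsilyloxy)phenyl]ethyl}-2-hydroxy-3-(3-methylbut-2-enyl)-4-(pivaloyloxy)benzoate | COC(=O)c1c(O)c(CC=C(C)C)c(OC(=O)C(C)(C)C)cc1CCc1ccc(O[Si](C)(C)C(C)(C)C)cc1 | intermediate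
17 | methyl 2,4-dihydroxy-6-[2-(4-hydroxyphenyl)ethyl]-3-(3-methylbut-2-enyl)benzoate | COC(=O)c1c(O)c(CC=C(C)C)c(O)cc1CCc1ccc(O)cc1 | intermediate
18 | 3-methylbut-2-enal | CC(C)=CC=O | starting material
19 | methyl 2-hydroxy-6-[2-(4-hydroxyphenyl)ethyl]-3-(3-methylbut-2-enyl)-5-(3-methylbut-2-enylidene)-4-oxocyclohexa-2,6-diene-1-carboxylate (ortho-quinone methide) | COC(=O)C1=C(CCc2ccc(O)cc2)C(=CC=C(C)C)C(=O)C(CC=C(C)C)=C1O | intermediate (not isolated)
20 | methyl 7-hydroxy-5-[2-(4-hydroxyphenyl)ethyl]-2,2-dimethyl-8-(3-methylbut-2-enyl)-2H-chromene-6-carboxylate | COC(=O)c1c(O)c(CC=C(C)C)c2c(c1CCc1ccc(O)cc1)C=CC(C)(C)O2 | target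

## Step count and risk

Total: 9 steps. Longest linear sequence: 8 steps (steps 1–4 and 6–9); step 5 is a one-step side branch.

Step 7 (key step, proposed new method) is the least certain.
- What may go wrong: 1,3-acyloxy migration to the allene, which is the usual course for alkyl-substituted alkynes, followed by other carbonylation or decomposition paths; 1,2-hydride shift at the carbene from the adjacent CH2 without uptake of CO; slow engagement of the electron-poor alkene terminus.
- Fallback (known chemistry, a Danheiser benzannulation of the same two fragments): it sets out from enal 7 and enyne 10 and returns to the route at triol 17. MeMgBr (THF, −78 °C) adds to the formyl group of 7 to give methyl (2E)-5-[4-(tert-butyldimethylsilyloxy)phenyl]-3-(1-hydroxyethyl)pent-2-enoate F1. Dess–Martin periodinane oxidises it to methyl (2E)-3-acetyl-5-[4-(tert-butyldimethylsilyloxy)phenyl]pent-2-enoate F2. Detrifluoroacetylative diazo transfer (LiN(SiMe3)2, CF3CO2CH2CF3, −78 °C; then MsN3, Et3N) gives methyl (2E)-5-[4-(tert-butyldimethylsilyloxy)phenyl]-3-(diazoacetyl)pent-2-enoate F3; this method is used because diazomethane would add to the fumarate-type alkene. Separately, the lithium acetylide of 10 is oxidised with LiOOt-Bu to the ynolate and silylated with i-Pr3SiOTf to triisopropyl[(5-methylhex-4-en-1-yn-1-yl)oxy]silane F4. Irradiation of F3 with F4 should cause a photochemical Wolff rearrangement to the vinylketene and its [2+2] addition to the ynol ether. Warming then gives four-electron ring opening and six-electron closure to methyl 6-{2-[4-(tert-butyldimethylsilyloxy)phenyl]ethyl}-2-hydroxy-3-(3-methylbut-2-enyl)-4-(triisopropylsilyloxy)benzoate F5. In F5 the ketene carbonyl carbon has become C2, the alkyne carbons C3 and C4, and the former diazo carbon C5. Bu4NF (THF, 0 °C) removes both silyl groups and gives 17.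

Step 4.
- What may go wrong: self-condensation of 4, migration of the new double bond out of conjugation with the ester through the dienamine, or incomplete equilibration to the E isomer.
- Fallback (stepwise, through a preformed enol ether): it sets out from 4 and returns at 7. Me3SiCl and Et3N in DMF give tert-butyldimethyl{4-[4-(trimethylsilyloxy)but-3-enyl]phenoxy}silane F6. A Mukaiyama aldol addition of F6 to 5 (BF3·OEt2, CH2Cl2, −78 °C) gives adduct 6, now isolated. MsCl and Et3N convert 6 into methyl 5-[4-(tert-butyldimethylsilyloxy)phenyl]-3-formyl-2-(methylsulfonyloxy)pentanoate F7, which eliminates under the same base to 7.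

Step 9.
- What may go wrong: low reactivity of C5, which is flanked by the arylethyl chain and sits on an ester-deactivated ring, so that self-condensation of the enal wins.
- Fallback (aryl propargyl ether Claisen route): it sets out from 17 and returns at 20. 3-Chloro-3-methylbut-1-yne with K2CO3 (1 equiv), KI and CuI (cat.) in acetone should alkylate O4, the most acidic phenol (para to the ester; O2 is tied up in the hydrogen bond and the ring-C phenol is less acidic), to give methyl 2-hydroxy-6-[2-(4-hydroxyphenyl)ethyl]-3-(3-methylbut-2-enyl)-4-[(2-methylbut-3-yn-2-yl)oxy]benzoate F8. Heating F8 in xylene at 140 °C should bring about Claisen rearrangement to C5 (the only free ortho position), a 1,5-hydrogen shift and oxa-6π closure to 20.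

Step 3.
- What may go wrong: over-reduction to the primary alcohol if the tetrahedral aluminium intermediate collapses before the quench.
- Fallback (two-step redox): it sets out from 3 and returns at 4. LiAlH4 (THF, 0 °C) reduces 3 fully to 4-[4-(tert-butyldimethylsilyloxy)phenyl]butan-1-ol F9, which Dess–Martin periodinane oxidises to 4.

## Further compounds

F1 | step 7 | methyl (2E)-5-[4-(tert-butyldimethylsilyloxy)phenyl]-3-(1-hydroxyethyl)pent-2-enoate (racemic) | COC(=O)/C=C(/C(C)O)CCc1ccc(O[Si](C)(C)C(C)(C)C)cc1
F2 | step 7 | methyl (2E)-3-acetyl-5-[4-(tert-butyldimethylsilyloxy)phenyl]pent-2-enoate | COC(=O)/C=C(/C(C)=O)CCc1ccc(O[Si](C)(C)C(C)(C)C)cc1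
F3 | step 7 | methyl (2E)-5-[4-(tert-butyldimethylsilyloxy)phenyl]-3-(diazoacetyl)pent-2-enoate | COC(=O)/C=C(/C(=O)C=[N+]=[N-])CCc1ccc(O[Si](C)(C)C(C)(C)C)cc1
F4 | step 7 | triisopropyl[(5-methylhex-4-en-1-yn-1-yl)oxy]silane | CC(C)=CCC#CO[Si](C(C)C)(C(C)C)C(C)C
F5 | step 7 | methyl 6-{2-[4-(tert-butyldimethylsilyloxy)phenyl]ethyl}-2-hydroxy-3-(3-methylbut-2-enyl)-4-(triisopropylsilyloxy)benzoate | COC(=O)c1c(O)c(CC=C(C)C)c(O[Si](C(C)C)(C(C)C)C(C)C)cc1CCc1ccc(O[Si](C)(C)C(C)(C)C)cc1
F6 | step 4 | tert-butyldimethyl{4-[4-(trimethylsilyloxy)but-3-enyl]phenoxy}silane (E/Z mixture) | C[Si](C)(C)OC=CCCc1ccc(O[Si](C)(C)C(C)(C)C)cc1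
F7 | step 4 | methyl 5-[4-(tert-butyldimethylsilyloxy)phenyl]-3-formyl-2-(methylsulfonyloxy)pentanoate (racemic diastereomer mixture) | COC(=O)C(OS(C)(=O)=O)C(C=O)CCc1ccc(O[Si](C)(C)C(C)(C)C)cc1
F8 | step 9 | methyl 2-hydroxy-6-[2-(4-hydroxyphenyl)ethyl]-3-(3-methylbut-2-enyl)-4-[(2-methylbut-3-yn-2-yl)oxy]benzoate | COC(=O)c1c(O)c(CC=C(C)C)c(OC(C)(C)C#C)cc1CCc1ccc(O)cc1
F9 | step 3 | 4-[4-(tert-butyldimethylsilyloxy)phenyl]butan-1-ol | OCCCCc1ccc(O[Si](C)(C)C(C)(C)C)cc1
A1 | alternative 1 | methyl 7-(methoxymethoxy)-5-{2-[4-(methoxymethoxy)phenyl]ethyl}-2,2-dimethyl-8-(3-methylbut-2-enyl)-2H-chromene-6-carboxylate | COCOc1c(C(=O)OC)c(CCc2ccc(OCOC)cc2)c2C=CC(C)(C)Oc2c1CC=C(C)C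
A2 | alternative 1 | 5-chloro-7-(methoxymethoxy)-2,2-dimethyl-8-(3-methylbut-2-enyl)-2H-chromene | COCOc1cc(Cl)c2C=CC(C)(C)Oc2c1CC=C(C)C
A3 | alternative 1 | {2-[4-(methoxymethoxy)phenyl]ethyl}magnesium bromide | COCOc1ccc(CC[Mg]Br)cc1
A4 | alternative 2 | methyl trans-4-hydroxy-6-{2-[4-(methoxymethoxy)phenyl]ethyl}-3-(3-methylbut-2-enyl)-2-oxocyclohex-3-ene-1-carboxylate (racemic, one enantiomer drawn) | COC(=O)[C@H]1[C@H](CCc2ccc(OCOC)cc2)CC(O)=C(CC=C(C)C)C1=O
A5 | alternative 2 | (3E)-1-[4-(methoxymethoxy)phenyl]-9-methyldeca-3,8-dien-5-one | COCOc1ccc(CC/C=C/C(=O)CCC=C(C)C)cc1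
A6 | alternative 3 | methyl 3-(3-methylbut-2-enyl)-2,4-bis(trimethylsilyloxy)-6-{2-[4-(tert-butyldimethylsilyloxy)phenyl]ethyl}benzoate | COC(=O)c1c(O[Si](C)(C)C)c(CC=C(C)C)c(O[Si](C)(C)C)cc1CCc1ccc(O[Si](C)(C)C(C)(C)C)cc1
A7 | alternative 3 | 5,5-dimethyl-2-(3-methylbut-2-enyl)-1,3-bis(trimethylsilyloxy)cyclohexa-1,3-diene | C[Si](C)(C)OC1=C(CC=C(C)C)C(O[Si](C)(C)C)=CC(C)(C)C1
A8 | alternative 3 | methyl 5-[4-(tert-butyldimethylsilyloxy)phenyl]pent-2-ynoate | COC(=O)C#CCCc1ccc(O[Si](C)(C)C(C)(C)C)cc1
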